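A direct plan would oxidise 3-bromo-4-methoxyphenol A1 to its quinone monoketal A2 and let the phenoxide of 4-(benzyloxy)-2-bromophenol A3 displace the vinylic bromide,
with zinc then rearomatising the adduct to the diaryl ether A4; debenzylation would give the bisphenol A5, fourfold bromination the pentabromide A6, and demethylation the target.
Its weakest steps would be:
(a) the ether-forming substitution on the bromo quinone monoketal with reductive rearomatisation, which would have no precedent (attack at the other enone carbon, ketal exchange, loss of aryl bromide to zinc);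
(b) the fourfold bromination of the assembled diaryl ether, where bromine can oxidise both para-oxygenated phenol rings and regiocontrol rests on rate differences alone, on the most precious material;
(c) the separate benzyl and methyl ether cleavages, two steps that would add no complexity.

Plan of the new route: the retrosynthesis cuts ring A itself, at C1–C2 and C3–C4 (ring A: C1 OH, C2 H, C3 Br, C4 OH, C5 Br, C6 OAr), and no aryl–oxygen bond.
Feature used: ring A is a para-hydroquinone whose contiguous carbons C4(OH)–C5(Br)–C6(OAr)–C1(OH) are the chain of mucobromic acid (lactone carbonyl, α-CBr, β-carbon, acetal carbon), while C2(H)–C3(Br) is 2-bromoacrolein minus its formyl group.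
Ring B comes first (a bought quinone plus HBr) and is tied through oxygen to the furanone β-carbon before ring A exists.
Ring A arises last, in one anionic annulation of the furanolate with 2-bromoacrolein that sets all six substituents.
No quinone ketal substitution, no bromination of a diaryl ether and no protecting group occur; all five bromines arrive in building blocks.

Key step: step 5

Remark on the chemistry: the acetal carbon of the furanone intermediates and the sp3 centres of the transient annulation intermediates are racemic or undefined; all are lost on aromatisation, and the target has no stereocentre. 2,6-Dibromo-1,4-benzoquinone, mucobromic acid and acrolein are taken as commercial. Ring B is numbered C1' (ether O), C2' (H), C3' (Br), C4' (OH), C5' (Br), C6' (Br).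

Step 1
Reactants: 1 2,6-dibromo-1,4-benzoquinone
Product: 2 2,3,5-tribromobenzene-1,4-diol
Conditions: HBr (48% aq., 3 equiv), AcOH, 0 °C → rt, under Ar
Reagents that add atoms: hydrogen bromide, SMILES Br
Why: Hydrobromination of a quinone, in which bromide adds in a 1,4-sense to one of the two equivalent unsubstituted ring carbons and the adduct enolises to the hydroquinone, so only one regioisomer can form and no stereocentre is created.

Step 2
Reactants: 3 mucobromic acid (3,4-dibromo-5-hydroxyfuran-2(5H)-one)
Product: 4 3,4-dibromo-5-methoxyfuran-2(5H)-one (racemic)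
Conditions: MeOH, H2SO4 (cat.), reflux
Reagents that add atoms: methanol, SMILES CO
Why: Acid-catalysed pseudoesterification (acetalisation of the cyclic lactol form) is the standard entry to 5-alkoxy-3,4-dihalofuranones; the acetal centre is racemic and is destroyed in step 5.

Step 3
Reactants: 2 2,3,5-tribromobenzene-1,4-diol; 4 3,4-dibromo-5-methoxyfuran-2(5H)-one
Product: 5 3-bromo-5-methoxy-4-(2,3,5-tribromo-4-hydroxyphenoxy)furan-2(5H)-one (racemic)
Conditions: K2CO3 (2.5 equiv), DMF, 0 °C → rt, under Ar; then aq. HCl
Reagents that add atoms: none
Why: Addition–elimination (vinylogous acyl substitution) of phenoxides at the β-carbon C-4 of 5-alkoxy-3,4-dihalofuran-2(5H)-ones is well known and leaves the α-bromine in place; in the dianion of 2 the oxygen flanked by one bromine and one hydrogen is both more basic and far less hindered than the one flanked by two bromines, so it should be the one that attacks, and no stereocentre is set.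

Step 4
Reactants: 6 acrolein (prop-2-enal)
Product: 8 2-bromoprop-2-enal (2-bromoacrolein), via 2,3-dibromopropanal 7 (not isolated)
Conditions: Br2 (1.0 equiv), CH2Cl2, −78 → 0 °C; then Et3N (1.05 equiv), 0 °C; short-path distillation, used fresh
Reagents that add atoms: bromine, SMILES BrBr
Why: Bromine addition to the alkene followed by E1cB dehydrobromination of the α-bromo aldehyde with Et3N is the standard preparation of 2-bromoacrolein; no stereocentre remains.

Step 5
Reactants: 5 3-bromo-5-methoxy-4-(2,3,5-tribromo-4-hydroxyphenoxy)furan-2(5H)-one; 8 2-bromoprop-2-enal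
Product: 12 3,5-dibromo-2-(2,3,5-tribromo-4-hydroxyphenoxy)benzene-1,4-diol, via dilithium furanolate 9 (not isolated), via oxa-bridged adduct 10 (not isolated), via formyl enedione 11 (not isolated)
Conditions: LiN(SiMe3)2 (2.1 equiv), THF, −78 °C; 8 (1.3 equiv), −78 → −20 °C; MeOH, 0 °C; aq. HCl, under Ar
Reagents that add atoms: none
Why: Proposed new method: LiN(SiMe3)2 removes the phenol proton and the acidic acetal proton at furanone C-5 to give the 5-methoxyfuran-2-olate 9, a 2,5-dioxygenated furan whose C-5 adds to the CH2 terminus of 8, after which the α-bromo enolate acylates the lactone carbonyl (Michael–Dieckmann sequence, formally an anionic Diels–Alder addition across furan C-5 and C-2) to give the bridged alkoxide 10. 10 collapses by opening the oxygen bridge at the former carbonyl carbon and expelling methoxide from the former C-5, which gives enedione 11; the methoxide, a hard nucleophile, then adds to the aldehyde and removes the formyl group as methyl formate by retro-Claisen cleavage, and the resulting bromo enedione enolate tautomerises to the hydroquinone. The closest known reaction types are the Hauser–Kraus annulation of phthalide anions with Michael acceptors, Diels–Alder reactions of 2,5-bis(silyloxy)furans that deliver hydroquinones, and the retro-Claisen deformylation of fully substituted β-keto aldehydes. Ring A closes as a six-membered carbocycle by an intermolecular conjugate addition (C1–C2) followed by an intramolecular enolate acylation (C3–C4) through a bicyclo[2.2.1] alkoxide, and no stereocentre is left because every sp3 centre of 10 and 11 becomes an aromatic carbon. The step needs regiocontrol (Br at C3, not C2), which the substrate should secure because the oxido group at C-2 makes C-5 the nucleophilic terminus, C-3 is blocked by bromine and only attack at the enal β-carbon gives an enolate that can cyclise, while reversible additions elsewhere are drained by the irreversible aromatisation; it also needs loss of the formyl group and not of bromide from 11, which should be favoured because the aldehyde between bromine and a ketone is the most electrophilic site for the methoxide released next to it and the fragmentation of its adduct leads straight to an aromatic phenoxide, and the aryl bromides meet no reagent capable of metal–halogen exchange.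

Compound list
1 | 2,6-dibromo-1,4-benzoquinone | O=C1C=C(Br)C(=O)C(Br)=C1 | starting material
2 | 2,3,5-tribromobenzene-1,4-diol | Oc1cc(Br)c(O)c(Br)c1Br | intermediate
3 | mucobromic acid (3,4-dibromo-5-hydroxyfuran-2(5H)-one) | OC1OC(=O)C(Br)=C1Br | starting material
4 | 3,4-dibromo-5-methoxyfuran-2(5H)-one (racemic) | COC1OC(=O)C(Br)=C1Br | intermediate
5 | 3-bromo-5-methoxy-4-(2,3,5-tribromo-4-hydroxyphenoxy)furan-2(5H)-one (racemic) | COC1OC(=O)C(Br)=C1Oc1cc(Br)c(O)c(Br)c1Br | intermediate
6 | acrolein (prop-2-enal) | C=CC=O | starting material
7 | 2,3-dibromopropanal (racemic, not isolated) | O=CC(Br)CBr | intermediate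
8 | 2-bromoprop-2-enal | C=C(Br)C=O | intermediate
9 | dilithium 3-bromo-5-methoxy-4-(2,3,5-tribromo-4-oxidophenoxy)furan-2-olate (not isolated) | [Li+].[Li+].COc1oc([O-])c(Br)c1Oc2cc(Br)c([O-])c(Br)c2Br | intermediate
10 | 2,6-dibromo-1-hydroxy-4-methoxy-5-(2,3,5-tribromo-4-hydroxyphenoxy)-7-oxabicyclo[2.2.1]hept-5-ene-2-carbaldehyde (present as lithium alkoxide, configuration undefined, not isolated) | O=CC1(Br)CC2(OC)OC1(O)C(Br)=C2Oc3cc(Br)c(O)c(Br)c3Br | intermediate
11 | 1,3-dibromo-2,5-dioxo-4-(2,3,5-tribromo-4-hydroxyphenoxy)cyclohex-3-ene-1-carbaldehyde (racemic, not isolated) | O=CC1(Br)CC(=O)C(Oc2cc(Br)c(O)c(Br)c2Br)=C(Br)C1=O | intermediate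
12 | 3,5-dibromo-2-(2,3,5-tribromo-4-hydroxyphenoxy)benzene-1,4-diol | Oc1cc(Br)c(O)c(Br)c1Oc1cc(Br)c(O)c(Br)c1Br | target

Total step count: 5
Longest linear sequence: 3 steps (1 → 2 → 5 → 12, or 3 → 4 → 5 → 12)

Steps most likely to fail

Step 5 (proposed new method). What may go wrong: conjugate addition through C-3 of the furanolate or 1,2-addition to the aldehyde without productive ring closure, aromatisation by loss of bromine instead of the formyl group, or displacement of the aryloxy group by methoxide at the enedione stage. The fallback gives up the ring construction and uses known chemistry; it sets out from 2 and comes back at 12. Commercial 2-fluoro-4-hydroxybenzaldehyde would be brominated at both positions ortho to the hydroxyl (Br2, NaOAc, AcOH) to 3,5-dibromo-2-fluoro-4-hydroxybenzaldehyde F1 and O-methylated (MeI, K2CO3, DMF) to 3,5-dibromo-2-fluoro-4-methoxybenzaldehyde F2. Nucleophilic aromatic substitution of the fluoride, activated by the ortho formyl group, by the less hindered oxygen of the dianion of 2 (K2CO3, DMF, 80 °C) should give 3,5-dibromo-4-methoxy-2-(2,3,5-tribromo-4-hydroxyphenoxy)benzaldehyde F3. Dakin-type Baeyer–Villiger oxidation (mCPBA, CH2Cl2; then K2CO3, MeOH) should give 3,5-dibromo-4-methoxy-2-(2,3,5-tribromo-4-hydroxyphenoxy)phenol F4, and BBr3 (CH2Cl2, −78 °C → rt) should cleave the methyl ether to 12.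

Step 3. What may go wrong: etherification through the more hindered, more acidic oxygen of 2, etherification at both oxygens, or air oxidation of the hydroquinone dianion. The fallback differentiates the two hydroxyls first; it sets out from 2 and comes back at 5. Silylation of the less hindered hydroxyl (tert-butyldimethylsilyl chloride, imidazole, DMF) should give 2,3,6-tribromo-4-[(tert-butyldimethylsilyl)oxy]phenol F5. The remaining hindered hydroxyl would be capped (chloromethyl methyl ether, i-Pr2NEt, CH2Cl2) to tert-butyl(dimethyl)[2,3,5-tribromo-4-(methoxymethoxy)phenoxy]silane F6, and Bu4NF (THF, 0 °C) would free 2,3,5-tribromo-4-(methoxymethoxy)phenol F7. Its single phenoxide would be condensed with 4 (K2CO3, DMF) to 3-bromo-5-methoxy-4-[2,3,5-tribromo-4-(methoxymethoxy)phenoxy]furan-2(5H)-one F8, and HCl in MeOH, which leaves the methyl acetal of the furanone unchanged, would remove the methoxymethyl group to give 5.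

Step 1. What may go wrong: redox exchange between the hydroquinone formed and unreacted quinone, which would lead on to over- and under-brominated hydroquinones. The fallback brominates at the hydroquinone stage; it sets out from 1 and comes back at 2. Reduction of 1 (Na2S2O4, EtOAc–H2O) would give 2,6-dibromobenzene-1,4-diol F9, whose only free ring positions are equivalent and lie ortho to the unhindered hydroxyl, so that Br2 (1.0 equiv, AcOH, 0 °C, reductive work-up) should give 2.

Further compounds
F1 | step 5 | 3,5-dibromo-2-fluoro-4-hydroxybenzaldehyde | O=Cc1cc(Br)c(O)c(Br)c1F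
F2 | step 5 | 3,5-dibromo-2-fluoro-4-methoxybenzaldehyde | COc1c(Br)cc(C=O)c(F)c1Br
F3 | step 5 | 3,5-dibromo-4-methoxy-2-(2,3,5-tribromo-4-hydroxyphenoxy)benzaldehyde | COc1c(Br)cc(C=O)c(Oc2cc(Br)c(O)c(Br)c2Br)c1Br
F4 | step 5 | 3,5-dibromo-4-methoxy-2-(2,3,5-tribromo-4-hydroxyphenoxy)phenol | COc1c(Br)cc(O)c(Oc2cc(Br)c(O)c(Br)c2Br)c1Br
F5 | step 3 | 2,3,6-tribromo-4-[(tert-butyldimethylsilyl)oxy]phenol | CC(C)(C)[Si](C)(C)Oc1cc(Br)c(O)c(Br)c1Br
F6 | step 3 | tert-butyl(dimethyl)[2,3,5-tribromo-4-(methoxymethoxy)phenoxy]silane | CC(C)(C)[Si](C)(C)Oc1cc(Br)c(OCOC)c(Br)c1Br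
F7 | step 3 | 2,3,5-tribromo-4-(methoxymethoxy)phenol | COCOc1c(Br)cc(O)c(Br)c1Br
F8 | step 3 | 3-bromo-5-methoxy-4-[2,3,5-tribromo-4-(methoxymethoxy)phenoxy]furan-2(5H)-one | COCOc1c(Br)cc(OC2=C(Br)C(=O)OC2OC)c(Br)c1Br
F9 | step 1 | 2,6-dibromobenzene-1,4-diol | Oc1c(Br)cc(O)cc1Br
A1 | direct plan | 3-bromo-4-methoxyphenol | COc1ccc(O)cc1Br
A2 | direct plan | 3-bromo-4,4-dimethoxycyclohexa-2,5-dien-1-one | COC1(OC)C=CC(=O)C=C1Br
A3 | direct plan | 4-(benzyloxy)-2-bromophenol | Oc1ccc(OCc2ccccc2)cc1Br
A4 | direct plan | 3-[4-(benzyloxy)-2-bromophenoxy]-4-methoxyphenol | COc1ccc(O)cc1Oc1ccc(OCc2ccccc2)cc1Br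
A5 | direct plan | 3-(2-bromo-4-hydroxyphenoxy)-4-methoxyphenol | COc1ccc(O)cc1Oc1ccc(O)cc1Br
A6 | direct plan | 2,6-dibromo-4-methoxy-3-(2,3,5-tribromo-4-hydroxyphenoxy)phenol | COc1cc(Br)c(O)c(Br)c1Oc1cc(Br)c(O)c(Br)c1Br
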